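The numbers in the tables were generated by integration from invented constants, noise included.

Late in the two earlier runs, at 3.00 min, the flasks look alike, though the epsilon flask was charged with 4.57 times the leaving ligand of the beta flask.

| setting | beta | epsilon | larch | elm | alder | birch |
|---|---|---|---|---|---|---|
| starting complex | 0.0020 M | 0.0020 M | 0.0020 M | 0.0020 M | 0.0020 M | 0.0020 M |
| leaving ligand | 0.46 mM | 2.1 mM | 0.600 mM | 1.00 mM | 1.50 mM | 2.50 mM |
| gas | 0.067 mM (held) | 0.067 mM (held) | 0.067 mM (held) | 0.067 mM (held) | 0.067 mM (held) | 0.067 mM (held) |
| remark | run made earlier | run made earlier |  |  |  |  |
| time |  |  | 3.0 min | 3.0 min | 3.0 min | 3.0 min |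

| run | time / min | complex with two exchanged / % | starting complex / % |
|---|---|---|---|
| beta | 0.250 | 0 | 93.7 |
| beta | 0.417 | 0.3 | 85.3 |
| beta | 0.833 | 5.2 | 77.4 |
| beta | 1.50 | 12.7 | 59.9 |
| beta | 3.00 | 35.1 | 34.6 |
| epsilon | 0.667 | 2.3 | 80.8 |
| epsilon | 1.33 | 10.7 | 64.5 |
| epsilon | 2.00 | 18.5 | 52.8 |
| epsilon | 2.50 | 27.0 | 46.2 |
| epsilon | 3.00 | 35.9 | 39.2 |

(scatter of a reading: 1 percentage point)

- at the start none of incoming ligand is dissolved
- steps thought possible: starting complex + incoming ligand -> leaving ligand + complex with one exchanged; complex with one exchanged + incoming ligand -> leaving ligand + complex with two exchanged; gas <-> incoming ligand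
- "hardly changes" means that all values lie within two and a half points (for a concentration: within two and a half percent of the largest)

- amount of complex with two exchanged at the end, in percent of the starting complex charged for larch, elm, alder, birch, in this order
- how the row runs (rises, then falls / hardly changes / falls all the way / rises all the way / falls, then rises)

I count exchanges. A complex with one exchanged has taken up one incoming ligand, and a complex with two exchanged has taken up two. So the exchanges made, in percent of the starting complex charged, equal the starting complex lost plus the complex with two exchanged, and the unread complex with one exchanged is not needed. At 3.00 min this sum is 100% in beta and 96.7% in epsilon. They differ by 3.8 percentage points, and that difference rests on 4 readings of scatter 1 point, so I read no clear effect of leaving ligand. In beta the sum at 1.50 min is 52.8%, half of its end value, so the line is straight.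

Averaged over both flasks and turned into a concentration, the incoming ligand consumed per minute is 0.657 mM min⁻¹, and I name this the uptake rate.

The rate of an exchange step is its rate constant times [complex] times [incoming ligand], and [leaving ligand] stands in neither step as a reactant. Yet the starting complex falls during the beta run and the sum does not slow. Now compare the uptake rate with the solution's capacity. At this rate, a solution holding 0.067 mM is emptied in 0.102 min. Because that time is far shorter than the run, I take the dissolved incoming ligand as a steady pool, a steady state: what arrives from the gas is what the complexes consume.

The beta and epsilon readings show no clear effect of leaving ligand on the sum, so I expect the same sum in each new flask at 3.0 min, and the same split. Birch, at 2.50 mM, lies above epsilon's 2.1 mM, so there I extrapolate. My row stands flat at the mean of the two end readings, 35.5%.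

The forecast gives 35.2%, 35.3%, 35.5% and 35.8%, a row that hardly changes, on the ground that “the reaction looks limited by gas dissolving”, and it climbs by 0.6 points where mine stays flat.

    starting complex + incoming ligand → leaving ligand + complex with one exchanged (k = 110 M⁻¹ s⁻¹)
    complex with one exchanged + incoming ligand → leaving ligand + complex with two exchanged (k = 170 M⁻¹ s⁻¹)
    gas ⇌ incoming ligand, rate k3*(csat - [incoming ligand]) (kL = 0.630 s⁻¹)

The flasks give 34.0%, 34.0%, 34.0% and 34.0%, so the row hardly changes, and it lies below my 35.5%. In the larch flask at 1.41 min, incoming ligand is made 1.00 times as fast as it is used up, each step taken net. Over 3.0 min the uptake rate gives 1.97 mM of exchanges, and each exchange frees one leaving ligand. So larch should hold 429% of its own charge of leaving ligand, and it holds 422%. Birch should hold 179%, and it holds 177%.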